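**Retrosynthetic overview**

1. Target ⇒ (ester C–O) the 3,4-diol ⇒ (C–H for C–O at the angular carbon) the 8a-hydroxymethyl triol ⇒ (RCM transform at C5=C6, ring B) a cyclopentane with a vinyl carbinol arm and a 3-methylbut-3-enyl arm ⇒ (vinyl addition to a lactol) a cis-fused bicyclic γ-lactone.
2. Key disconnection: that lactone ⇒ 4-(3-methylbut-3-en-1-yl)furan-2(5H)-one + 1-isopropylcyclopropanol. A copper-catalysed enantioselective homoenolate (3+2) annulation (conjugate addition, then aldol) makes the C8a–C1 and C3a–C3 bonds of ring A at once and brings in C1, C2, C3, the hydroxyl and the isopropyl group.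
3. Enabling feature (azulene locants of the target): on ring A (C1–C2–C3–C3a–C8a) the methyl on C8a, the C3a–C4 bond and the 3-OH are all cis, while H-3a, the isopropyl group and ring-B carbon C8 lie on the other face. The methyl carbon and C4 can therefore be the OCH2 and C=O of a cis-fused butyrolactone, which turns the trans-fused 5-7 system into a cis-bicyclo[3.3.0]octane problem (an enolate of a preformed cycloheptenone would close ring A cis to ring B and put the hydroxyl trans to the methyl).
4. Order of rings: temporary lactone ring (already in the butenolide) → ring A (key step, three contiguous stereocentres) → ring B (RCM, trans-fused by construction). The lactone is then taken apart: its C=O becomes C4 (lactol, vinyl Grignard), its OCH2 becomes the angular methyl (tosylate, hydride).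
5. Both partners of the key step are one step from catalogue compounds (Negishi coupling; Kulinkovich cyclopropanol synthesis).

Key step: step 3

Remark: azulene locants are used for the bicyclic compounds (C3 carbinol, C3a ring-fusion CH, C4 oxygen-bearing CH, C5=C6, C8a quaternary carbon); methyl 2-methylpropanoate, 4-bromo-2-methylbut-1-ene and 4-bromofuran-2(5H)-one are taken to be commercial.

**Route**

Step 1
Reactants: 1 methyl 2-methylpropanoate
Product: 2 1-(propan-2-yl)cyclopropan-1-ol
Conditions: EtMgBr (2.4 equiv), Ti(OiPr)4 (15 mol%), Et2O, 0 → 20 °C; then 10% aq. H2SO4, 0 °C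
Reagents that add atoms: ethylmagnesium bromide, CC[Mg]Br
Why: Kulinkovich reaction: the titanacyclopropane generated from two equivalents of EtMgBr on tetravalent titanium acts as a 1,2-dicarbanion equivalent toward the ester carbonyl and delivers the cyclopropanol; no stereocentre is formed.

Step 2
Reactants: 3 4-bromo-2-methylbut-1-ene; 4 4-bromofuran-2(5H)-one
Product: 6 4-(3-methylbut-3-en-1-yl)furan-2(5H)-one, via (3-methylbut-3-en-1-yl)zinc bromide 5 (not isolated)
Conditions: Zn dust (1.5 equiv), LiCl, THF, 50 °C; then 4, PdCl2(dppf) (3 mol%), THF, 50 °C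
Reagents that add atoms: none
Why: Direct zinc insertion gives the alkylzinc bromide, which undergoes Negishi cross-coupling (oxidative addition of zerovalent palladium into the vinylogous acyl bromide C4–Br, transmetalation, reductive elimination) without touching the lactone or the 1,1-disubstituted alkene; dppf suppresses β-hydride elimination.

Step 3
Reactants: 6 4-(3-methylbut-3-en-1-yl)furan-2(5H)-one; 2 1-(propan-2-yl)cyclopropan-1-ol
Product: 9 (3aR,6R,6aR)-6-hydroxy-3a-(3-methylbut-3-en-1-yl)-6-(propan-2-yl)hexahydro-1H-cyclopenta[c]furan-1-one, via ethyl(4-methyl-3-oxopentyl)zinc 7 (not isolated), via ethylzinc lactone enolate 8 (not isolated)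
Conditions: 2 (1.5 equiv), Et2Zn (1.5 equiv), toluene, 0 → 25 °C; then Cu(OTf)2 (5 mol%), BINOL-derived N,N-bis(1-phenylethyl)phosphoramidite (10 mol%, antipode giving 3aR), 6, −20 → 25 °C; aq. NH4Cl
Reagents that add atoms: none
Why: Proposed new method: Et2Zn deprotonates 2 and the strained zinc cyclopropoxide opens to the zinc homoenolate 7; transmetalation to the chiral copper complex (monovalent copper, formed from Cu(OTf)2 and the organozinc), π-complexation, oxidative addition at C4 of 6 and reductive elimination form the first bond and leave the zinc lactone enolate 8, whose α-carbon then adds to the pendant isopropyl ketone to form the second bond. The closest known reaction types are the copper–phosphoramidite-catalysed enantioselective conjugate addition of dialkylzinc reagents to unsaturated lactones and to β-substituted cyclic enones, the copper-catalysed conjugate addition of zinc homoenolates to enones, and the formal (3+2) annulation of cyclopropanol-derived zinc homoenolates with doubly activated alkenes; new here are the ketone homoenolate, the β,β-disubstituted butenolide acceptor and the in-flask aldol closure. Only ring A is closed, in a 5-exo-trig aldol addition (enolexo mode) that follows the intermolecular conjugate addition. C3a (quaternary) is set by the ligand through delivery of the alkyl group to the Re face of C4 of 6; C6a is set by the lactone ring, because the new five-membered ring can only be cis-fused to it; C6 is set by the zinc-bridged closed transition state that places the carbinol oxygen syn to the lactone carbonyl (concave face) and the isopropyl group on the convex face, which is also the more stable arrangement. The step needs 1,4- instead of 1,2-addition, C–C bond formation at the hindered β-carbon before protonation or γ-deprotonation, and aldol attack by the lactone enolate only; these are secured by the soft copper nucleophile, the weakly basic organozinc medium and the regiospecific generation of the enolate five atoms from the only ketone. Because the OCH2 carbon (future angular methyl) and the carbonyl carbon (future C4) are held cis by the lactone, the cis-bicyclo[3.3.0] product already carries the relative configuration of C8a, C3a and C3 of the target.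

Step 4
Reactants: 9 (3aR,6R,6aR)-6-hydroxy-3a-(3-methylbut-3-en-1-yl)-6-(propan-2-yl)hexahydro-1H-cyclopenta[c]furan-1-one
Product: 10 (3aR,6R,6aR)-3a-(3-methylbut-3-en-1-yl)-6-(propan-2-yl)hexahydro-1H-cyclopenta[c]furan-1,6-diol (lactol; both C1 epimers)
Conditions: i-Bu2AlH (2.5 equiv), CH2Cl2, −78 °C; aq. potassium sodium tartrate
Reagents that add atoms: none
Why: Partial reduction of a lactone at low temperature (the aluminium hemiacetalate does not collapse at −78 °C) gives the lactol; the extra hydride is consumed by the tertiary hydroxyl and the ring-A stereocentres are untouched.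

Step 5
Reactants: 10 (3aR,6R,6aR)-3a-(3-methylbut-3-en-1-yl)-6-(propan-2-yl)hexahydro-1H-cyclopenta[c]furan-1,6-diol
Product: 12 (1R,2S,3R)-3-(hydroxymethyl)-2-[(1S)-1-hydroxyprop-2-en-1-yl]-3-(3-methylbut-3-en-1-yl)-1-(propan-2-yl)cyclopentan-1-ol, via ring-opened hydroxy aldehyde 11 (not isolated)
Conditions: CH2=CHMgBr (5 equiv), THF, −78 → 0 °C; aq. NH4Cl
Reagents that add atoms: vinylmagnesium bromide, C=C[Mg]Br
Why: Excess Grignard reagent opens the lactol to the magnesium alkoxide of aldehyde 11 and adds to it under chelation control: magnesium bridges the aldehyde oxygen and the cis tertiary alkoxide on the neighbouring ring carbon, and the vinyl group attacks the carbonyl face turned away from the quaternary ring carbon, which should give the (1S) carbinol (1,2-addition of a Grignard reagent to an aldehyde).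

Step 6
Reactants: 12 (1R,2S,3R)-3-(hydroxymethyl)-2-[(1S)-1-hydroxyprop-2-en-1-yl]-3-(3-methylbut-3-en-1-yl)-1-(propan-2-yl)cyclopentan-1-ol
Product: 13 (3R,3aS,4S,8aR)-8a-(hydroxymethyl)-6-methyl-3-(propan-2-yl)-1,2,3,3a,4,7,8,8a-octahydroazulene-3,4-diol
Conditions: second-generation Grubbs catalyst RuCl2(=CHPh)(H2IMes)(PCy3) (5 mol%), 1,4-benzoquinone (10 mol%), CH2Cl2 (5 mM), 40 °C
Reagents that add atoms: none
Why: Ring-closing metathesis between the vinyl carbinol and the 1,1-disubstituted alkene gives the trisubstituted C5=C6 bond of seven-membered ring B with loss of ethene; the ring is trans-fused because the two arms are trans on ring A, and no stereocentre is touched.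

Step 7
Reactants: 13 (3R,3aS,4S,8aR)-8a-(hydroxymethyl)-6-methyl-3-(propan-2-yl)-1,2,3,3a,4,7,8,8a-octahydroazulene-3,4-diol
Product: 14 [(3R,3aS,4S,8aR)-3,4-dihydroxy-6-methyl-3-(propan-2-yl)-2,3,3a,4,7,8-hexahydroazulen-8a(1H)-yl]methyl 4-methylbenzenesulfonate
Conditions: TsCl (1.1 equiv), pyridine, CH2Cl2, 0 °C
Reagents that add atoms: 4-methylbenzenesulfonyl chloride, Cc1ccc(cc1)S(Cl)(=O)=O
Why: Sulfonylation distinguishes the hydroxyl groups by degree of substitution: the primary CH2OH reacts, while the hindered secondary allylic and the tertiary hydroxyl should not at 0 °C.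

Step 8
Reactants: 14 [(3R,3aS,4S,8aR)-3,4-dihydroxy-6-methyl-3-(propan-2-yl)-2,3,3a,4,7,8-hexahydroazulen-8a(1H)-yl]methyl 4-methylbenzenesulfonate
Product: 15 (3R,3aS,4S,8aS)-6,8a-dimethyl-3-(propan-2-yl)-1,2,3,3a,4,7,8,8a-octahydroazulene-3,4-diol
Conditions: LiEt3BH (5 equiv), THF, 0 → 65 °C; aq. NH4Cl
Reagents that add atoms: none
Why: SN2 displacement of the primary sulfonate by LiEt3BH, a hydride donor strong enough for neopentyl-type sulfonates; the two free hydroxyls are held as alkoxytriethylborates during the reaction, and the former lactone OCH2 becomes the angular methyl without touching a stereocentre.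

Step 9
Reactants: 15 (3R,3aS,4S,8aS)-6,8a-dimethyl-3-(propan-2-yl)-1,2,3,3a,4,7,8,8a-octahydroazulene-3,4-diol
Product: 16 (3R,3aS,4S,8aS)-3-hydroxy-6,8a-dimethyl-3-(propan-2-yl)-1,2,3,3a,4,7,8,8a-octahydroazulen-4-yl 4-methoxybenzoate
Conditions: 4-MeOC6H4COCl (1.5 equiv), DMAP (0.2 equiv), Et3N, CH2Cl2, 0 → 25 °C
Reagents that add atoms: 4-methoxybenzoyl chloride, COc1ccc(cc1)C(Cl)=O
Why: DMAP-catalysed acylation (nucleophilic catalysis via the N-acylpyridinium ion) esterifies the only acylable hydroxyl, the secondary allylic one, with retention because the C4–O bond is not broken; the tertiary carbinol stays free.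

**Compound list**

1 | methyl 2-methylpropanoate | COC(=O)C(C)C | starting material
2 | 1-(propan-2-yl)cyclopropan-1-ol | CC(C)C1(O)CC1 | intermediate
3 | 4-bromo-2-methylbut-1-ene | CC(=C)CCBr | starting material
4 | 4-bromofuran-2(5H)-one | O=C1OCC(Br)=C1 | starting material
5 | (3-methylbut-3-en-1-yl)zinc bromide | CC(=C)CC[Zn]Br | intermediate (not isolated)
6 | 4-(3-methylbut-3-en-1-yl)furan-2(5H)-one | CC(=C)CCC1=CC(=O)OC1 | intermediate
7 | ethyl(4-methyl-3-oxopentyl)zinc (zinc homoenolate) | CC[Zn]CCC(=O)C(C)C | intermediate (not isolated)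
8 | ethyl{[(4R)-4-(3-methylbut-3-en-1-yl)-4-(4-methyl-3-oxopentyl)-4,5-dihydrofuran-2-yl]oxy}zinc (ethylzinc lactone enolate) | CC[Zn]OC1=C[C@@](CCC(C)=C)(CCC(=O)C(C)C)CO1 | intermediate (not isolated)
9 | (3aR,6R,6aR)-6-hydroxy-3a-(3-methylbut-3-en-1-yl)-6-(propan-2-yl)hexahydro-1H-cyclopenta[c]furan-1-one | O=C1OC[C@]2(CCC(C)=C)CC[C@@](O)(C(C)C)[C@H]12 | intermediate
10 | (3aR,6R,6aR)-3a-(3-methylbut-3-en-1-yl)-6-(propan-2-yl)hexahydro-1H-cyclopenta[c]furan-1,6-diol (both C1 epimers) | OC1OC[C@]2(CCC(C)=C)CC[C@@](O)(C(C)C)[C@H]12 | intermediate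
11 | (1R,2R,5R)-2-hydroxy-5-(hydroxymethyl)-5-(3-methylbut-3-en-1-yl)-2-(propan-2-yl)cyclopentane-1-carbaldehyde (ring-opened hydroxy aldehyde) | O=C[C@@H]1[C@@](CO)(CCC(C)=C)CC[C@@]1(O)C(C)C | intermediate (not isolated)
12 | (1R,2S,3R)-3-(hydroxymethyl)-2-[(1S)-1-hydroxyprop-2-en-1-yl]-3-(3-methylbut-3-en-1-yl)-1-(propan-2-yl)cyclopentan-1-ol | C=C[C@H](O)[C@@H]1[C@@](CO)(CCC(C)=C)CC[C@@]1(O)C(C)C | intermediate
13 | (3R,3aS,4S,8aR)-8a-(hydroxymethyl)-6-methyl-3-(propan-2-yl)-1,2,3,3a,4,7,8,8a-octahydroazulene-3,4-diol | O[C@H]1C=C(C)CC[C@@]2(CO)CC[C@@](O)(C(C)C)[C@H]12 | intermediate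
14 | [(3R,3aS,4S,8aR)-3,4-dihydroxy-6-methyl-3-(propan-2-yl)-2,3,3a,4,7,8-hexahydroazulen-8a(1H)-yl]methyl 4-methylbenzenesulfonate | O[C@H]1C=C(C)CC[C@@]2(COS(=O)(=O)c3ccc(C)cc3)CC[C@@](O)(C(C)C)[C@H]12 | intermediate
15 | (3R,3aS,4S,8aS)-6,8a-dimethyl-3-(propan-2-yl)-1,2,3,3a,4,7,8,8a-octahydroazulene-3,4-diol | O[C@H]1C=C(C)CC[C@@]2(C)CC[C@@](O)(C(C)C)[C@H]12 | intermediate
16 | (3R,3aS,4S,8aS)-3-hydroxy-6,8a-dimethyl-3-(propan-2-yl)-1,2,3,3a,4,7,8,8a-octahydroazulen-4-yl 4-methoxybenzoate | COc1ccc(C(=O)O[C@H]2C=C(C)CC[C@@]3(C)CC[C@@](O)(C(C)C)[C@H]23)cc1 | target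

**Step count and risks**

Total steps: 9. Longest linear sequence: 8 (steps 2 to 9); step 1 is a one-step branch that joins at step 3.

Steps most likely to fail:

Step 3 (Proposed new method). The homoenolate may fail to add to the trisubstituted, enolizable butenolide (γ-deprotonation of 6 to the furanolate, or protonation of 7), or the copper complex may discriminate the two faces of C4 poorly. The fallback uses known chemistry, racemic and stepwise, followed by resolution. Starting again from 6 and 2, the zinc homoenolate is added under CuBr·SMe2 catalysis in the presence of Me3SiCl (chlorosilane-accelerated conjugate addition), which traps the adduct as the racemic silyl ketene acetal trimethyl{[4-(3-methylbut-3-en-1-yl)-4-(4-methyl-3-oxopentyl)-4,5-dihydrofuran-2-yl]oxy}silane F1. TiCl4 in CH2Cl2 at −78 °C then closes ring A by an intramolecular Mukaiyama aldol addition to the racemic hydroxy lactone rac-(3aR*,6R*,6aR*)-6-hydroxy-3a-(3-methylbut-3-en-1-yl)-6-(propan-2-yl)hexahydro-1H-cyclopenta[c]furan-1-one F2, which should have the same cis-fused, isopropyl-exo relative configuration for steric reasons. F2 is opened with (S)-1-phenylethylamine and AlMe3 to two diastereomeric hydroxy amides; (1R,2R,5R)-2-hydroxy-5-(hydroxymethyl)-5-(3-methylbut-3-en-1-yl)-N-[(1S)-1-phenylethyl]-2-(propan-2-yl)cyclopentane-1-carboxamide F3 is separated by chromatography or crystallization and relactonized with TsOH in toluene at 80 °C, which returns to 9.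

Step 8. Hydride attack at sulfur (S–O cleavage back to 13) or intramolecular displacement of the sulfonate by the cis tertiary alkoxide (bridged ether formation) may outrun SN2 substitution at the neopentyl carbon. The fallback cleaves the C–O bond by a radical instead of an ionic path. From 13, 1,1′-thiocarbonyldiimidazole in THF should acylate only the primary hydroxyl to give O-{[(3R,3aS,4S,8aR)-3,4-dihydroxy-6-methyl-3-(propan-2-yl)-2,3,3a,4,7,8-hexahydroazulen-8a(1H)-yl]methyl} 1H-imidazole-1-carbothioate F4; Bu3SnH and AIBN in toluene at 110 °C (Barton–McCombie deoxygenation) then return to 15, bypassing 14.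

Step 5. Facial selectivity in the Grignard addition may be poor if chelation to the tertiary alkoxide does not dominate. In the fallback the carbinol epimers are not separated but carried together through steps 6 to 8. From 15 (then a mixture of C4 epimers), MnO2 in CH2Cl2 oxidizes the allylic alcohol of both epimers to the single enone (3R,3aR,8aS)-3-hydroxy-6,8a-dimethyl-3-(propan-2-yl)-2,3,3a,7,8,8a-hexahydroazulen-4(1H)-one F5. Me4NBH(OAc)3 in MeCN/AcOH at −20 °C then reduces it by intramolecular hydride delivery from the boron bound to the 3-hydroxyl (the face of the angular methyl), which should return to 15 as the (4S) epimer.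

Further compounds
F1 | step 3 | trimethyl{[4-(3-methylbut-3-en-1-yl)-4-(4-methyl-3-oxopentyl)-4,5-dihydrofuran-2-yl]oxy}silane (racemic) | CC(=C)CCC1(CCC(=O)C(C)C)COC(O[Si](C)(C)C)=C1
F2 | step 3 | rac-(3aR*,6R*,6aR*)-6-hydroxy-3a-(3-methylbut-3-en-1-yl)-6-(propan-2-yl)hexahydro-1H-cyclopenta[c]furan-1-one (both enantiomers) | O=C1OC[C@]2(CCC(C)=C)CC[C@@](O)(C(C)C)[C@H]12.O=C1OC[C@@]2(CCC(C)=C)CC[C@](O)(C(C)C)[C@@H]12
F3 | step 3 | (1R,2R,5R)-2-hydroxy-5-(hydroxymethyl)-5-(3-methylbut-3-en-1-yl)-N-[(1S)-1-phenylethyl]-2-(propan-2-yl)cyclopentane-1-carboxamide | C[C@H](NC(=O)[C@@H]1[C@@](CO)(CCC(C)=C)CC[C@@]1(O)C(C)C)c1ccccc1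
F4 | step 8 | O-{[(3R,3aS,4S,8aR)-3,4-dihydroxy-6-methyl-3-(propan-2-yl)-2,3,3a,4,7,8-hexahydroazulen-8a(1H)-yl]methyl} 1H-imidazole-1-carbothioate | O[C@H]1C=C(C)CC[C@@]2(COC(=S)n3ccnc3)CC[C@@](O)(C(C)C)[C@H]12
F5 | step 5 | (3R,3aR,8aS)-3-hydroxy-6,8a-dimethyl-3-(propan-2-yl)-2,3,3a,7,8,8a-hexahydroazulen-4(1H)-one | O=C1C=C(C)CC[C@@]2(C)CC[C@@](O)(C(C)C)[C@H]12
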